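- At early times Q is still going in, during the 40 h feed, so we read the late stretch of each fed run, where L and X turn Q into G.

common to all: L 10 mol%
- elm: Q 0.022 M (fed, over 40 h); X 1.2 equiv; run made earlier
- oak: Q 0.057 M (fed, over 40 h); X 1.2 equiv; run made earlier
- cedar: Q 0.089 M (fed, over 40 h); X 1.2 equiv; run made earlier
- Saturday's: Q 0.10 M (fed, over 40 h); X 1.20 equiv; time 15 d; volume of the second phase over the first 1.0
- Thursday's: Q 0.030 M; X 1.20 equiv; everything together at the start; time 15 d; volume of the second phase over the first 1.0

| run | time / d | G / % |
|---|---|---|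
| elm | 0.833 | 2.3 |
| elm | 2.08 | 11.9 |
| elm | 5.00 | 29.9 |
| elm | 10.0 | 48.9 |
| oak | 2.50 | 29.8 |
| oak | 5.00 | 51.3 |
| oak | 8.00 | 66.0 |
| oak | 10.0 | 71.7 |
| cedar | 1.25 | 16.4 |
| cedar | 4.00 | 54.9 |
| cedar | 6.00 | 67.4 |
| cedar | 10.0 | 79.0 |

(each reading ± 0.5 percentage points)

- charges count per volume of the first phase; a concentration in a rate is the amount of a species over the volume of its own phase; every rate counts per litre of the first phase
- the earlier runs hold the two phases in the same ratio of volumes as the flask asked about
- where the amount of Q changes, what is given in equivalents or mol% on it follows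
- percentages count the whole charge, also what has not yet gone in

* the winner by amount of G, in percent of the Q charged; "neither" if no more than 2 percentage points parts them (Saturday's / Thursday's / neither)
* how much G is there at the end, in percent of the Q charged: Saturday's
* how much G is there at the end, in percent of the Q charged: Thursday's

- Let r be the reciprocal of the share of charged Q not yet G; with everything present at the start, r begins at 1.
- We assume that, past any feed, r climbs straight, with a slope proportional to the charge c_Q.
- Slope per M of Q, over each run's last stretch: elm 0.201 L mol⁻¹ h⁻¹, oak 0.216 L mol⁻¹ h⁻¹, cedar 0.199 L mol⁻¹ h⁻¹.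
- X at 1.20 equiv, L at 10 mol% and the phase ratio 1.0 stand the same in the runs and in both flasks, so we let the slope carry them.
- Cedar's line, run back to time zero, starts at r = 0.521, and using that start instead of 1 moves Saturday's by 0.77 percentage points, less than the margin.
- The slope has to be known too: the runs' range moves Thursday's from 68.2% to 70.0%.
- So we commit to the mean, 0.205 L mol⁻¹ h⁻¹, as κ, the late slope of r per M of Q charged, an apparent second-order constant.
- Thursday's: r = 1 + κ c_Q t gives 68.9%.
- Saturday's, borrowing cedar's start: r = 0.521 + κ c_Q t gives 87.4%.
- The gap of 18 points is wider than the margin, so we name Saturday's.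
- The forecast says Saturday's, with 87% and 69%: “close to proportional to the charge”.
- The flasks give Saturday's, with 88.1% for Saturday's and 69.3% for Thursday's.

    Q + J → G + L (k = 3.60 L mol⁻¹ h⁻¹)
    2 J → Z (k = 0.863 L mol⁻¹ h⁻¹)
    L + X ⇌ J + D (K = 0.644, k = 3.73 L mol⁻¹ h⁻¹)

- Thursday's result, read back, gives κ = 0.209 L mol⁻¹ h⁻¹, inside the runs' range.
- If κ c_Q grows in step with L, a neighbour of Thursday's with 17 mol% of L should reach 79.0%; it gives 79.8%.
- Neither flask has come to rest at 15 d: Saturday's still holds 12% of its Q, and Thursday's 31%.
- At 150 d, Saturday's G stands at >99.9%.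
- At 150 d, Thursday's G stands at 98.8%, with Q down to 1.24%.

The readings were computed on assumed constants, noise included.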